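**Retrosynthetic overview**

1. The target is (3R,5S)-1-(4-hydroxy-3-methoxyphenyl)dodecane-3,5-diyl diacetate, the syn-diacetate (C1 = benzylic CH2). In reverse, the endgame frees the phenol from its acetate, acetylates O5, and opens a tetrahydropyran by hydrogenolysis of its benzylic C1–O bond.
2. Enabling feature: the benzylic carbon C1 on the 4-oxygenated 3-methoxyphenyl ring stands 1,5 to carbinol C5, with C3–O between them. O5 can therefore be tied to C1 in a six-membered ring (O, C1, C2, C3, C4, C5), and C1 serves as a temporary stereocentre that hydrogenolysis later erases.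
3. Key disconnection C4–C5 (with C3–O): a Prins cyclization of (S)-1-aryl-but-3-en-1-ol with octanal builds the all-cis 2-aryl-6-heptyl-tetrahydropyran-4-ol, the only ring formed, and sets C5 and C3 from C1. A Mitsunobu displacement with acetic acid then inverts C3 into the syn series.
4. The homoallylic alcohol comes from Keck allylation of vanillin acetate. The aryl acetate is the only protecting group and keeps the arene electron-poor for the Prins step.

Key step: step 2

Remark: vanillin acetate, octanal and allyltributylstannane are taken as commercial; the chain locants C1–C12 of the target are used for all intermediates.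

**Route**

Step 1
Reactants: 1 vanillin acetate (4-formyl-2-methoxyphenyl acetate)
Product: 2 4-[(1S)-1-hydroxybut-3-en-1-yl]-2-methoxyphenyl acetate
Conditions: (S)-BINOL (20 mol%), Ti(OiPr)4 (10 mol%), 4 Å MS, allylSnBu3 (1.2 equiv), CH2Cl2, −20 °C; aq. NaHCO3 work-up
Reagents that add atoms: allyltributylstannane, C=CC[Sn](CCCC)(CCCC)CCCC
Why: Keck asymmetric allylation, in which the (S)-BINOL–Ti(IV) Lewis acid activates the aldehyde and directs allyl transfer to one carbonyl face, should set the (S)-benzylic carbinol under neutral conditions that leave the aryl acetate intact.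

Step 2
Reactants: 2 4-[(1S)-1-hydroxybut-3-en-1-yl]-2-methoxyphenyl acetate; 3 octanal
Product: 5 4-[(2S,4R,6S)-6-heptyl-4-hydroxytetrahydro-2H-pyran-2-yl]-2-methoxyphenyl acetate, via pyranyl trifluoroacetate 4 (not isolated)
Conditions: octanal (1.5 equiv), TFA (10 equiv), CH2Cl2, 0 °C to rt; evaporate; then NaHCO3 (cat.), MeOH, 0 °C
Reagents that add atoms: trifluoroacetic acid, OC(=O)C(F)(F)F (one of its oxygen atoms remains as the C3 hydroxyl oxygen)
Why: TFA condenses alcohol 2 with octanal 3 to the (E)-oxocarbenium ion, whose terminal alkene carbon (C4) attacks the oxocarbenium carbon (C5) through a chair transition state and leaves a secondary tetrahydropyranyl cation at C3 that trifluoroacetate captures; this is the classical acid-mediated Prins cyclization of a homoallylic alcohol with an aldehyde, a reaction type established for 1-arylbut-3-en-1-ols. The tetrahydropyran closes by a cationic 6-endo-trig C–C bond formation of the alkene onto the O-tethered oxocarbenium ion. The new C5 stereocentre is controlled by the benzylic stereocentre C1, because aryl and heptyl both sit equatorial in the chair (2,6-cis), and the new C3 stereocentre by equatorial capture of the delocalized ring cation, so the (2S,4R,6S) all-cis isomer is expected. The step needs ring closure to outrun 2-oxonia-Cope rearrangement, aldehyde exchange and benzylic ionization, which would erode the enantiomeric purity; the acetylated phenol together with the meta-methoxy group keeps the arene non-donating and should secure this. The closing methanolysis relies on the far higher acyl-transfer reactivity of the trifluoroacetate, so that hydrogencarbonate in cold methanol should free the C3 alcohol without touching the aryl acetate.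

Step 3
Reactants: 5 4-[(2S,4R,6S)-6-heptyl-4-hydroxytetrahydro-2H-pyran-2-yl]-2-methoxyphenyl acetate
Product: 6 (2S,4S,6S)-2-(4-acetoxy-3-methoxyphenyl)-6-heptyltetrahydro-2H-pyran-4-yl acetate
Conditions: PPh3, DIAD, AcOH, THF, 0 °C to rt
Reagents that add atoms: acetic acid, CC(=O)O
Why: Mitsunobu reaction, in which the equatorial alcohol is activated as its alkoxyphosphonium ion and displaced by acetate along the unhindered axial trajectory, should invert the carbinol carbon (ring 4R to 4S, i.e. C3 of the target in its final R configuration, syn to O5) and install the first acetate at the same time.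

Step 4
Reactants: 6 (2S,4S,6S)-2-(4-acetoxy-3-methoxyphenyl)-6-heptyltetrahydro-2H-pyran-4-yl acetate
Product: 7 (3R,5S)-1-(4-acetoxy-3-methoxyphenyl)-5-hydroxydodecan-3-yl acetate
Conditions: H2 (1–4 bar), Pd(OH)2/C, EtOAc–AcOH, rt
Reagents that add atoms: none
Why: Catalytic hydrogenolysis of a benzylic ether should cleave only the ring C1–O bond, the one benzylic C–O bond in the molecule, which opens the ring to the C1 methylene and the free C5 alcohol without touching C3, C5 or the esters.

Step 5
Reactants: 7 (3R,5S)-1-(4-acetoxy-3-methoxyphenyl)-5-hydroxydodecan-3-yl acetate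
Product: 8 (3R,5S)-1-(4-acetoxy-3-methoxyphenyl)dodecane-3,5-diyl diacetate
Conditions: Ac2O, pyridine, DMAP (cat.), CH2Cl2, rt
Reagents that add atoms: acetic anhydride, CC(=O)OC(C)=O
Why: DMAP-catalysed acetylation of the secondary alcohol proceeds with retention at C5, and any 1,3-acetyl migration between O3 and O5 during step 4 is without consequence because both positions end as acetates.

Step 6
Reactants: 8 (3R,5S)-1-(4-acetoxy-3-methoxyphenyl)dodecane-3,5-diyl diacetate
Product: 9 (3R,5S)-1-(4-hydroxy-3-methoxyphenyl)dodecane-3,5-diyl diacetate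
Conditions: N2H4·H2O (1.1 equiv), MeCN, 0 °C
Reagents that add atoms: none
Why: Chemoselective hydrazinolysis of an aryl ester should cleave only the phenolic acetate, since phenoxide is a far better leaving group than a secondary alkoxide, leaving the two alkyl acetates in place.

**Compound list**

1 | vanillin acetate (4-formyl-2-methoxyphenyl acetate) | O=Cc1ccc(OC(C)=O)c(OC)c1 | starting material
2 | 4-[(1S)-1-hydroxybut-3-en-1-yl]-2-methoxyphenyl acetate | C=CC[C@H](O)c1ccc(OC(C)=O)c(OC)c1 | intermediate
3 | octanal | CCCCCCCC=O | starting material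
4 | (2S,4R,6S)-2-(4-acetoxy-3-methoxyphenyl)-6-heptyltetrahydro-2H-pyran-4-yl trifluoroacetate (all-cis) | CCCCCCC[C@H]1C[C@@H](OC(=O)C(F)(F)F)C[C@@H](c2ccc(OC(C)=O)c(OC)c2)O1 | intermediate (not isolated)
5 | 4-[(2S,4R,6S)-6-heptyl-4-hydroxytetrahydro-2H-pyran-2-yl]-2-methoxyphenyl acetate (all-cis, equatorial OH) | CCCCCCC[C@H]1C[C@@H](O)C[C@@H](c2ccc(OC(C)=O)c(OC)c2)O1 | intermediate
6 | (2S,4S,6S)-2-(4-acetoxy-3-methoxyphenyl)-6-heptyltetrahydro-2H-pyran-4-yl acetate (2,6-cis, axial OAc) | CCCCCCC[C@H]1C[C@H](OC(C)=O)C[C@@H](c2ccc(OC(C)=O)c(OC)c2)O1 | intermediate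
7 | (3R,5S)-1-(4-acetoxy-3-methoxyphenyl)-5-hydroxydodecan-3-yl acetate | CCCCCCC[C@H](O)C[C@H](OC(C)=O)CCc1ccc(OC(C)=O)c(OC)c1 | intermediate
8 | (3R,5S)-1-(4-acetoxy-3-methoxyphenyl)dodecane-3,5-diyl diacetate | CCCCCCC[C@H](OC(C)=O)C[C@H](OC(C)=O)CCc1ccc(OC(C)=O)c(OC)c1 | intermediate
9 | (3R,5S)-1-(4-hydroxy-3-methoxyphenyl)dodecane-3,5-diyl diacetate | CCCCCCC[C@@H](C[C@@H](CCc1ccc(O)c(OC)c1)OC(C)=O)OC(C)=O | target

**Totals and risks**

Total step count: 6. Longest linear sequence: 6 steps (1 to 9); octanal 3 enters in step 2.

Steps most likely to fail: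

1. Step 2. 2-Oxonia-Cope rearrangement and aldehyde exchange of the oxocarbenium ion, or ionization at the benzylic carbon, may compete with ring closure, eroding the enantiomeric purity and scrambling the side chains. The fallback exchanges the roles of the partners, so that the stereogenic carbinol is aliphatic and the aryl-conjugated oxocarbenium ion is the stable one. Setting out from octanal 3, a Keck allylation with (R)-BINOL/Ti(OiPr)4 and allyltributylstannane should give (S)-undec-1-en-4-ol F1, a step that forms the same C4–C5 bond. TFA-mediated Prins cyclization of F1 with vanillin acetate 1, followed by the same cold methanolysis of trifluoroacetate 4, should come back to the route at 5.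

2. Step 4. Hydrogenolysis of the secondary benzylic ether may be slow on the acyloxy-substituted arene, and forcing conditions may begin to saturate the aromatic ring. The fallback uses ionic instead of catalytic reduction. Setting out from 6, hydrazinolysis as in step 6 would free the phenol to give (2S,4S,6S)-2-heptyl-6-(4-hydroxy-3-methoxyphenyl)tetrahydro-2H-pyran-4-yl acetate F2. The para-hydroxy group now stabilizes a benzylic cation, so Et3SiH/TFA in CH2Cl2 at −20 to 0 °C should cleave the C1–O bond reductively to (3R,5S)-5-hydroxy-1-(4-hydroxy-3-methoxyphenyl)dodecan-3-yl acetate F3. Acetylation of both hydroxyl groups (Ac2O, pyridine, DMAP) comes back to the route at 8.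

3. Step 3. Elimination of the activated alcohol to a dihydropyran, or sluggish displacement by the weakly acidic acetic acid, may compete with the SN2 inversion. The fallback uses oxidation and reduction instead of substitution. Setting out from 5, Dess–Martin oxidation would give 4-[(2S,6S)-6-heptyl-4-oxotetrahydro-2H-pyran-2-yl]-2-methoxyphenyl acetate F4. L-Selectride in THF at −78 °C should deliver hydride along the equatorial trajectory to give the axial alcohol 4-[(2S,4S,6S)-6-heptyl-4-hydroxytetrahydro-2H-pyran-2-yl]-2-methoxyphenyl acetate F5. Acetylation (Ac2O, pyridine, DMAP), which would also restore any aryl acetate lost to the hydride, comes back to the route at 6.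

**Further compounds**

F1 | step 2 | (S)-undec-1-en-4-ol | CCCCCCC[C@H](O)CC=C
F2 | step 4 | (2S,4S,6S)-2-heptyl-6-(4-hydroxy-3-methoxyphenyl)tetrahydro-2H-pyran-4-yl acetate | CCCCCCC[C@H]1C[C@H](OC(C)=O)C[C@@H](c2ccc(O)c(OC)c2)O1
F3 | step 4 | (3R,5S)-5-hydroxy-1-(4-hydroxy-3-methoxyphenyl)dodecan-3-yl acetate | CCCCCCC[C@H](O)C[C@H](OC(C)=O)CCc1ccc(O)c(OC)c1
F4 | step 3 | 4-[(2S,6S)-6-heptyl-4-oxotetrahydro-2H-pyran-2-yl]-2-methoxyphenyl acetate | CCCCCCC[C@H]1CC(=O)C[C@@H](c2ccc(OC(C)=O)c(OC)c2)O1
F5 | step 3 | 4-[(2S,4S,6S)-6-heptyl-4-hydroxytetrahydro-2H-pyran-2-yl]-2-methoxyphenyl acetate | CCCCCCC[C@H]1C[C@H](O)C[C@@H](c2ccc(OC(C)=O)c(OC)c2)O1
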